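The easy step comes first: every turnover on either substrate spends one coupling partner, so the first thing to count is partner against substrate.

left-handed substrate 20 mM; coupling partner 1.50 equiv (fed, over 25 min); precatalyst 18 mol%; right-handed substrate 20 mM; time 2.0 h; the fed solution adds 0.25 times the starting volume

    coupling partner + catalyst + left-handed substrate → catalyst + left-handed product (k1 = 4700 M⁻² min⁻¹)
    coupling partner + catalyst + right-handed substrate → catalyst + right-handed product (k2 = 2000 M⁻² min⁻¹)
    precatalyst → catalyst (k3 = 0.023 min⁻¹)
    catalyst ⇌ dormant form (K4 = 1.4, k4 = 0.032 min⁻¹)

- catalyst is single-handed; left-handed substrate and right-handed substrate are mirror images of each other, charged as a racemate, each of them at the stated concentration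
- charges are per starting volume, the dose included; the dosed solution carries all of it
- the reaction counts as stopped when no species that holds the left-handed substrate and right-handed substrate together changes by six tenths of a point or more over the second half of the time
- run time (flask): 2.0 h

1. at 2.0 h, what has stopped the reaction, if anything has (it is still moving / no working catalyst is left / forward and back rates have come level / all of the left-handed substrate has reacted)
2. conversion of left-handed substrate and right-handed substrate together at 2.0 h
3. amount of left-handed product at 2.0 h, in percent of the left-handed substrate and right-handed substrate together charged

The equivalents stand on the left-handed substrate, so by my reckoning this flask holds 30.0 mM of partner against 40.0 mM of racemate, less partner than substrate, which makes partner the limiting reagent. Conversion therefore meets 75.0%, the partner ceiling: the conversion that the charged partner pays for at one partner per substrate. My figure is 75.0%.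

Both steps share partner and catalyst, so in logarithms the left-handed remainder is always 2.35 times the right-handed one, that ratio being the selectivity factor. At the ceiling the two remainders, as fractions of their own charges, add to 50.0%. A right-handed remainder of 40.0% is 0.398 decades down, which puts the left-handed substrate 0.935 decades down, at 11.6%. The sum, 51.6%, is close enough, and left-handed product comes to 44.2%.

The time ladder runs upward from there. Catalyst and dormant form relax in 0.211 h, but precatalyst goes on supplying fresh catalyst with the longer half-life of 0.50 h, so the equilibrium share of catalyst in catalyst plus dormant form, 41.7%, is a late limit, and I take it, on the whole catalyst charge, as my late figure for catalyst. Near those remainders, partner decays pseudo-first-order with a half-life of 0.447 h, just shorter than the precatalyst's 0.50 h. The later 1.00 h of the run spans 2.24 partner half-lives, so I expect partner still draining and the flask still moving.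

The forecast gives it is still moving, >99.9% and 50%, on different grounds from mine: “Taking equivalents and mol% on the 40 mM racemate”.

The flask gives it is still moving, with 73.5% conversion and 43.9% left-handed product, so the forecast and the flask part on conversion, and the base of the equivalents is where the two reckonings differ. The flask has not come to rest: the largest change over the second half of the time is 3.9 percentage points. At 2.00 h, 2.0% of the partner remains, with 12% of the left-handed and 41% of the right-handed charge. Left until 20.0 h, the flask reaches 75.0% conversion and 44.5% left-handed product, level with the ceiling.

For the neighbour flask charged with 0.600 equiv of partner, the ceiling gives 30.0%. That neighbour's computed conversion is 30.0%.

(The numbers of this flask are invented; what happens was integrated by code.)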